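In the closed runs the sum of target and starting material stays put, at 99.9% in the last south-west reading, so each target counts as one turnover of the enzyme, and you can count turnovers without fitting a mechanism. The east run shows second substrate to be the limiting reagent: its last reading of 64.8% is 1.30 mM of target against a charge of 1.3 mM.

| flask | starting material | second substrate | free enzyme | impurity | remark | time |
|---|---|---|---|---|---|---|
| south-west | 2 mM | 2 mM | 0.40 µM | 0.14 µM | run made earlier |  |
| east | 2 mM | 1.3 mM | 0.40 µM | 0.14 µM | run made earlier |  |
| west | 2 mM | 3 mM | 0.40 µM | 0.14 µM | run made earlier |  |
| birch | 2.0 mM (fed, over 2.00 min) | 2.00 mM | 0.40 µM | 0.14 µM | all but starting material at the start; starting material goes in evenly over 2.00 min, the run ends at 2.5 min | 2.5 min |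
| elm | 2.0 mM | 2.00 mM | 0.40 µM | 0.14 µM | one stirred flow tank at steady state, fed with the mixture as stated, mean residence time 2.5 min |  |
| ash | 2.0 mM | 2.00 mM | 0.40 µM | 0.14 µM | a closed flask charged with all of it at once and left for 2.5 min | 2.5 min |
| maple | 2.0 mM | 2.00 mM (fed, over 2.00 min) | 0.40 µM | 0.14 µM | all but second substrate at the start; second substrate goes in evenly over 2.00 min, the run ends at 2.5 min | 2.5 min |

south-west run (percent of the starting material charged)

| time / s | target / % | starting material / % |
|---|---|---|
| 25.0 | 25.0 | 75.4 |
| 50.0 | 45.6 | 54.5 |
| 60.0 | 52.5 | 46.9 |
| 90.0 | 70.3 | 29.6 |

east run (percent of the starting material charged)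

| time / min | target / % | starting material / % |
|---|---|---|
| 0.833 | 43.5 | 57.3 |
| 1.50 | 61.8 | 38.7 |
| 2.50 | 65.1 | 34.8 |
| 3.00 | 64.8 | 34.5 |

west run (percent of the starting material charged)

| time / min | target / % | starting material / % |
|---|---|---|
| 0.417 | 25.7 | 75.0 |
| 1.00 | 54.1 | 46.2 |
| 2.00 | 85.0 | 14.9 |
| 3.00 | 96.4 | 4.5 |

(readings scatter by 0.5 percentage points)

- the set-up with the highest amount of target at the outlet or at the end, in percent of the starting material put in ("none" if the first two lie within 2 percentage points) (birch / elm / ash / maple / none)
- amount of target at the outlet or at the end, in percent of the starting material put in, birch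
- amount of target at the outlet or at the end, in percent of the starting material put in, elm
- amount of target at the outlet or at the end, in percent of the starting material put in, ash
- amount of target at the outlet or at the end, in percent of the starting material put in, maple

- the stated concentrations are those of everything mixed, before any reaction; amounts are the same in each set-up
- the analysis behind the earlier runs scatters by 0.5 percentage points, standard deviation
- the feed brings no volume worth counting
- the earlier runs were made in a closed, stirred flask

Per charged enzyme, the whole charge costs

demand = starting material / free enzyme = 5000 turnovers.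

Now ask which inputs must be known well. The stated value of free enzyme need not be, for this reckoning: south-west has the same free enzyme and impurity as elm and ash, so an error in the stated number moves demand and read speed by one factor, and it cancels. Second substrate matches starting material here, which puts the ceiling at 100% and keeps the fraction left of each equal. The number to know well is the turnovers per charged enzyme per second, divided by the fraction of starting material left. South-west gives two readings of it:

early = demand × ln(left at 25.0 s / left at 50.0 s) / interval = 64.9 s⁻¹

late = demand × ln(left at 60.0 s / left at 90.0 s) / interval = 76.7 s⁻¹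

Call the late value the speed per fraction left. Ash continues south-west from its last reading, and elm's balance is demand × (1 − left) = speed × left × residence time:

ash left = 11.8%, so target 88.2%

elm left = 30.3%, so target 69.7%

The early value would give 86.4% and 66.1%, so elm is the more sensitive. The late value suits elm, whose 30.3% left lies between the 46.9% and 29.6% of the late readings.

The forecast gives birch 72%, elm 70%, ash 88% and maple 82%, with ash best, holding of starting material that “keeping it high is best, and feeding it hurts”.

The flasks give birch 72.9%, elm 71.3%, ash 89.9% and maple 81.6%, with ash best. Speed per fraction left, reckoned back from these, is 82.7 s⁻¹ in elm and 89.4 s⁻¹ in ash over its last stretch, both above the read 76.7 s⁻¹.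

    starting material + free enzyme ⇌ first complex (K = 310 M⁻¹, k = 1.30 × 10⁶ M⁻¹ s⁻¹)
    first complex → loaded enzyme + first product (k = 340 s⁻¹)
    second substrate + loaded enzyme ⇌ second complex (K = 2000 M⁻¹, k = 1.60 × 10⁶ M⁻¹ s⁻¹)
    second complex → free enzyme + target (k = 350 s⁻¹)
    2 first complex ⇌ resting dimer, settled at all times (K = 8.60 × 10⁵ M⁻¹)
    free enzyme + impurity → spent catalyst (k = 1.20 × 10⁸ M⁻¹ s⁻¹)

In this scheme first complex falls back to free enzyme and starting material with a rate constant of 4190 s⁻¹, faster than the 340 s⁻¹ with which it goes on to loaded enzyme. The equilibrium constant of that uptake times the starting material charged to ash is 0.620.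

All runs come from a simulation from invented constants.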